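## The problem

Compound 30 is a labdane-type bicycle. Ring A (C1–C5, C10) and ring B (C5–C10) are trans-fused across C5–C10, ring B holds the trisubstituted C7=C8 olefin with the C17 methyl, and C9 carries a five-carbon chain (C11–C15, methyl on C13) ending in a primary acetate. Five of the six stereocentres are contiguous in the bicycle (C2, C3, C5, C9, C10); the sixth, C13, is isolated on the chain. The quaternary C10 and its neighbour C5 define the ring fusion and must be set together and in absolute terms. Once they exist, the axial C10 and C4 methyls close one face of ring A, so oxygen at C2 can be placed under substrate control, and C9 settles with its chain equatorial whenever it lies next to a C8 carbonyl. C13 is too far from the rings to be controlled from them and must arrive in an enantiopure chain fragment. The oxygen pattern is the second difficulty: a cis-2,3-diol on the face of H5, whose axial, neopentyl C3 hydroxyl stays free while C2–OH and C15–OH are acetylated. The acetates (base, hydride, organometallics), the monoacylated cis-diol (acyl migration) and the C7=C8 olefin (acid-promoted shift to C8=C9) are the fragile parts and should appear late. The feature that opens the molecule is ring A itself: C3 bears oxygen next to C4, and the C5–C10 bond joins a tertiary C5 (H, C6) to a quaternary C10 (CH3, C9) with C6 and C9 trans. That is the substitution pattern of the cyclohex-2-enone formed when a 1-methoxy-3-siloxybutadiene adds across the Cα=Cβ bond of an (E)-2-methyl enal.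

## Retrosynthesis

**Acetates and protecting groups (30 to 28).** The two O–acyl bonds at C2 and C15 are cut first, giving triol 29. Carrying an acetate further back is excluded by the hydroxide, hydride, amide-base and Grignard steps that precede. Both can be cut together because the axial C3 hydroxyl beside the C4 methyls is the slowest to acylate. Triol 29 comes from 28 (acetonide, silyl ether) by one acidic hydrolysis. The forward steps must tell C2–OH from C3–OH and must not move the olefin.

**C8–C17 (28 to 25).** The C17 methyl is cut at sp2 carbon C8, through enol triflate 27, back to the C8 ketone 25. The neighbouring option, methyl addition to the ketone and dehydration, would spread the olefin over C7=C8, C8=C9 and C8=C17; the triflate fixes it. Ketone 25 is simpler by one carbon and one olefin and makes C9 epimerisable. The forward enolisation must take a C7 hydrogen, not the C9 hydrogen.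

**C8–C9, ring B (25 to 24).** Ring B is opened between C8 and C9, leaving ring A with an acyl radical precursor on C5 (selenoester 24) and a C9=C11 olefin on C10. Cutting C9–C11 instead would mean alkylating a bicyclic ketone next to the quaternary centre. Cutting C9–C10 leads to cationic chemistry in which the diol is a burden. In 24 the whole chain is already present. The forward step must close 6-exo at C9 faster than reduction or decarbonylation and place the chain equatorial.

**Ring A oxidation level (24 to 18).** Selenoester 24 comes from ester 22 through acid 23, and acetonide 22 from diol 21. The C3–H bond is then cut to hydroxy ketone 20 and the C2–O bond to enone 18. Dihydroxylation of a C2=C3 olefin would make both C–O bonds at once but was set aside because the C9=C11 olefin would compete. Enone 18 has two stereocentres fewer. Oxygen must enter C2 on the face away from the axial methyls, and hydride must reach C3 along the equatorial path so that the C3 hydroxyl is axial and cis to it.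

**C4–CH3 bonds (18 to 16).** Both C4 methyls are removed to give enone 16, in which C4 is the only enolisable position. They cannot be placed earlier, because the diene terminus of the cycloaddition must be unsubstituted.

**C9=C11 (16 to 7 and 14).** The chain is detached at a C9=C11 double bond (Wittig), giving aldehyde 7 and phosphonium salt 14. The olefin is not in the target but is the radical acceptor needed later, and the cut makes the route convergent. C13 arrives in 14, made from prochiral diester 8 by enzymatic desymmetrisation (9) and end-group differentiation (10–13). Either antipode of the half-ester would serve, since exchanging the order in which the two termini are reduced inverts the fragment. The Wittig reaction must choose the aldehyde over the enone and the ester.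

**C1–C10 and C4–C5, ring A (7 to 3 and 5).** Enone 7 is the acid-unmasked [4+2] adduct of siloxydiene 5 and (E)-enal 3. No other cut of ring A creates the quaternary centre and its trans neighbour in one operation from achiral, acyclic material. The forward reaction must be regioselective, must add to C=C and not to C=O, and must be face-selective under a chiral boron Lewis acid.

**Enal and diene (3 to 1 and 2; 5 to 4).** The Cα=Cβ bond of 3 is cut by cross-metathesis to ester 1 and methacrolein 2, which must give the E olefin. Diene 5 is the silyl enol ether of enone 4.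

## Roads not taken

Three other disconnections were weighed.

Alternative 1: The cut is C8–C9, and the organising step is the 6-exo addition of the acyl radical from phenyl selenoester A2 to C9 of the C9=C11 olefin, giving ketone A1.
- Merits: ring B, the C8 carbonyl needed for the C17 methyl and the C9 configuration come in one neutral step that tolerates acetonide and silyl ether, with the full chain and C13 in place.
- Weak points: A2 already contains C2, C3, C5, C10 and C13, and the cut says nothing about how the quaternary C10 and its trans neighbour C5 are made in absolute terms. No chiral-pool cyclohexane with that pattern is at hand.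
- Comparison: in ring B construction the two plans are equal, because the chosen plan uses the same closure in step 17 (A1 is 25, A2 is 24). The chosen plan adds a catalytic origin for ring A, at the price of placing the radical step late in a longer sequence.

Alternative 2: The cut is C2–C3. Divalent samarium (SmI2) couples the two formyl groups of dialdehyde A4 and closes ring A as the cis-diol A3, one selective acetylation from 30.
- Merits: at the end this road is better than the chosen one. Both carbinol centres form in the ring-closing step, no diol protecting group is needed, and the C15 acetate and C7=C8 olefin, which SmI2 tolerates, are already present.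
- Weak points: A4 must already hold ring B with C5, C9, C10 and C13 and two different formyl arms, which is no easier than the original problem. The neopentyl C3 aldehyde may be reduced rather than coupled. Cis selectivity is usual, but which cis-diol forms (H5 face or C20 face) is not secured.
- Comparison: the chosen plan sets C2 and C3 in two separate, predictable operations and pays with an acetonide and extra steps. In return its hard stereochemistry (C5, C10) is solved first and by catalyst.

Alternative 3: The cut is C9–C10. SnCl4 protonates the C5=C10 olefin of β-keto ester A6 and the enol carbon C9 traps the C10 cation, giving the trans-fused bicyclic keto ester A5.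
- Merits: this is the most proven way to a trans-decalin with an angular methyl. It is cheap, needs no chiral catalyst for the ring fusion, and A5 offers the C8 ketone and a C11 ester as handles. As a ring-forming event it is more robust than a radical closure.
- Weak points: the acetonide must survive a strong Lewis acid. C2 and C3 must be made enantioselectively on the monocycle and then control C5 and C10 across the ring, which is uncertain. The chain must be built outward from the neopentyl C11 after cyclisation, with C13 added in a further coupling.
- Comparison: the chosen plan sets against this a cycloaddition whose C=C versus C=O selectivity is less certain. It controls the absolute configuration by catalyst and attaches the complete chain in one Wittig step.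

Key step: step 3

Remark: locants C1–C20 follow the labdane numbering of 30 throughout. The C9=C11 olefin of 16–24 is written Z, as expected from an unstabilised ylide; its geometry has no consequence because both carbons become sp3 in step 17.

## Steps

Step 1
Reactants: 1 methyl pent-4-enoate; 2 methacrolein (2-methylprop-2-enal)
Product: 3 methyl (E)-5-methyl-6-oxohex-4-enoate
Conditions: second-generation Grubbs catalyst (H2IMes)(PCy3)Cl2Ru=CHPh (3 mol %), 2 (3 equiv), CH2Cl2, 40 °C
Reagents that add atoms: none
Why: Olefin cross-metathesis of a terminal olefin with the 1,1-disubstituted, electron-poor methacrolein; the homodimer of 1 re-enters by secondary metathesis, and the trisubstituted enal should form under thermodynamic control as the E isomer that the key step needs.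

Step 2
Reactants: 4 (E)-4-methoxybut-3-en-2-one
Product: 5 (E)-tert-butyl[(4-methoxybuta-1,3-dien-2-yl)oxy]dimethylsilane
Conditions: TBSOTf, Et3N, Et2O, 0 °C to rt
Reagents that add atoms: tert-butyldimethylsilyl triflate, CC(C)(C)[Si](C)(C)OS(=O)(=O)C(F)(F)F
Why: Soft enolisation and O-silylation of the vinylogous ester (silyl enol ether formation) with retention of the E methoxyvinyl geometry; the tert-butyldimethylsilyl ether is chosen over the trimethylsilyl one because it resists the strongly acidic catalyst of step 3.

Step 3
Reactants: 3 methyl (E)-5-methyl-6-oxohex-4-enoate; 5 (E)-tert-butyl[(4-methoxybuta-1,3-dien-2-yl)oxy]dimethylsilane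
Product: 7 methyl 3-[(1R,2S)-2-formyl-2-methyl-5-oxocyclohex-3-en-1-yl]propanoate, via methoxy enol silyl ether cycloadduct 6 (not isolated)
Conditions: (S)-tetrahydro-1-(2-methylphenyl)-3,3-diphenyl-1H,3H-pyrrolo[1,2-c][1,3,2]oxazaborole (20 mol %) protonated with HN(SO2CF3)2 (17 mol %), 5 (1.5 equiv), CH2Cl2, −78 to −40 °C; then CF3CO2H, CH2Cl2, 0 °C
Reagents that add atoms: none
Why: The N-protonated oxazaborolidine binds the formyl oxygen of 3 anti to C10 with a formyl C–H···O contact, so the s-trans enal lies over one aryl face of the catalyst and its C=C is activated; diene 5 then adds in a concerted, asynchronous [4+2] in which the nucleophilic CH2 terminus (C4) bonds to the β-carbon (C5) ahead of the bond from the methoxy-bearing terminus (C1) to the α-carbon (C10). The closest known reaction type is the cationic-oxazaborolidine-catalysed Diels–Alder reaction of 2-methyl enals, including β-substituted ones, and of siloxydienes, together with the thermal addition of 1-methoxy-3-siloxybutadienes to methacrolein-type enals, which gives the same constitution. Ring A is closed by the intermolecular cycloaddition itself, both ring bonds (C1–C10 and C4–C5) forming in one six-membered transition state; trifluoroacetic acid then hydrolyses the enol silyl ether of 6 and expels methanol to leave the C1=C2–C3=O enone. The relative configuration of the new stereocentres C5 and C10 follows from the E geometry of 3 and suprafacial addition, which place C6 and the formyl carbon C9 trans. Their absolute configuration comes from the catalyst: on the formyl C–H···O model the (S)-catalyst shields the Si face of the α-carbon, the diene enters on the Re face, and (1R,2S)-7 results. The step needs regioselectivity, secured by the polarisation of both partners; addition to C=C and not to C=O, favoured by the crowded boron-bound carbonyl and by a silyl group too bulky for fast silyl transfer and aldol-type turnover; and facial selectivity, secured by the two-point binding of the formyl group. There is no endo/exo question because C1 loses its stereocentre on elimination.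

Step 4
Reactants: 8 dimethyl 3-methylpentanedioate (dimethyl 3-methylglutarate)
Product: 9 (R)-5-methoxy-3-methyl-5-oxopentanoic acid
Conditions: pig liver esterase, pH 7 phosphate buffer, 20% MeOH, −10 °C; then acidify and extract
Reagents that add atoms: water, O
Why: Enzymatic desymmetrisation of a prochiral diester; the esterase is known to hydrolyse one enantiotopic ester group of 3-methylglutarates preferentially to the (R)-half ester, which sets C13.

Step 5
Reactants: 9 (R)-5-methoxy-3-methyl-5-oxopentanoic acid
Product: 10 methyl (R)-5-hydroxy-3-methylpentanoate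
Conditions: BH3·SMe2, THF, 0 °C to rt; MeOH quench
Reagents that add atoms: none
Why: Chemoselective borane reduction; the carboxylic acid is reduced through its acyloxyborane far faster than the methyl ester, so the acid carbon becomes C15.

Step 6
Reactants: 10 methyl (R)-5-hydroxy-3-methylpentanoate
Product: 11 methyl (R)-5-(tert-butyldimethylsilyloxy)-3-methylpentanoate
Conditions: TBSCl, imidazole, DMF, rt
Reagents that add atoms: tert-butyldimethylsilyl chloride, CC(C)(C)[Si](C)(C)Cl
Why: Standard silylation of a primary alcohol; the ether should survive the later basic, radical and organometallic steps and leaves with the acetonide in step 20.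

Step 7
Reactants: 11 methyl (R)-5-(tert-butyldimethylsilyloxy)-3-methylpentanoate
Product: 12 (S)-5-(tert-butyldimethylsilyloxy)-3-methylpentan-1-ol
Conditions: i-Bu2AlH (2.2 equiv), CH2Cl2, −78 to 0 °C; aqueous potassium sodium tartrate
Reagents that add atoms: none
Why: Ester reduction by an aluminium hydride; the former ester carbon becomes C11 and the stereocentre is untouched (the descriptor changes only through priorities).

Step 8
Reactants: 12 (S)-5-(tert-butyldimethylsilyloxy)-3-methylpentan-1-ol
Product: 13 (R)-tert-butyl[(5-iodo-3-methylpentyl)oxy]dimethylsilane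
Conditions: I2, PPh3, imidazole, CH2Cl2, 0 °C
Reagents that add atoms: iodine, II
Why: Appel-type iodination of a primary alcohol under buffered conditions that leave the silyl ether intact.

Step 9
Reactants: 13 (R)-tert-butyl[(5-iodo-3-methylpentyl)oxy]dimethylsilane
Product: 14 [(R)-5-(tert-butyldimethylsilyloxy)-3-methylpentyl]triphenylphosphonium iodide
Conditions: PPh3, MeCN, 80 °C
Reagents that add atoms: triphenylphosphine, c1ccc(cc1)P(c1ccccc1)c1ccccc1
Why: SN2 quaternisation of the phosphine by a primary iodide gives the Wittig salt.

Step 10
Reactants: 14 [(R)-5-(tert-butyldimethylsilyloxy)-3-methylpentyl]triphenylphosphonium iodide; 7 methyl 3-[(1R,2S)-2-formyl-2-methyl-5-oxocyclohex-3-en-1-yl]propanoate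
Product: 16 methyl 3-[(1R,2R)-2-[(1Z,4S)-6-(tert-butyldimethylsilyloxy)-4-methylhex-1-en-1-yl]-2-methyl-5-oxocyclohex-3-en-1-yl]propanoate, via phosphonium ylide 15 (not isolated)
Conditions: NaN(SiMe3)2, THF, −78 to 0 °C; then 7, −78 to −20 °C
Reagents that add atoms: none
Why: Wittig olefination; the unstabilised ylide should add to the aldehyde at −78 °C much faster than to the enone carbonyl or the ester, and C10 has no α-hydrogen to lose. The Z olefin is expected, but its geometry is irrelevant.

Step 11
Reactants: 16 methyl 3-[(1R,2R)-2-[(1Z,4S)-6-(tert-butyldimethylsilyloxy)-4-methylhex-1-en-1-yl]-2-methyl-5-oxocyclohex-3-en-1-yl]propanoate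
Product: 18 methyl 3-[(1S,2R)-2-[(1Z,4S)-6-(tert-butyldimethylsilyloxy)-4-methylhex-1-en-1-yl]-2,6,6-trimethyl-5-oxocyclohex-3-en-1-yl]propanoate, via C4-monomethyl ketone 17 (not isolated)
Conditions: MeI (6 equiv), KOt-Bu (2.3 equiv, slow addition), THF, −40 to 0 °C
Reagents that add atoms: iodomethane, CI
Why: Exhaustive α-methylation through the potassium enolate; C4 is the only enolisable position of the enone (C2 is vinylic, C10 quaternary, so no dienolate). Keeping MeI in excess while the base is added slowly should trap the ketone enolate before the far less acidic ester arm reacts.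

Step 12
Reactants: 18 methyl 3-[(1S,2R)-2-[(1Z,4S)-6-(tert-butyldimethylsilyloxy)-4-methylhex-1-en-1-yl]-2,6,6-trimethyl-5-oxocyclohex-3-en-1-yl]propanoate
Product: 20 methyl 3-[(1S,2S,4S)-2-[(1Z,4S)-6-(tert-butyldimethylsilyloxy)-4-methylhex-1-en-1-yl]-4-hydroxy-2,6,6-trimethyl-5-oxocyclohexyl]propanoate, via C2 hydroperoxide 19 (not isolated)
Conditions: Mn(dpm)3 [tris(2,2,6,6-tetramethylheptane-3,5-dionato)manganese] (5 mol %), PhSiH3, O2 (1 atm), i-PrOH/CH2Cl2, 0 °C; then P(OEt)3
Reagents that add atoms: dioxygen, O=O
Why: Mukaiyama-type reductive α-hydroxylation; a manganese hydride transfers a hydrogen atom to C1 of the enone, the C2 radical is trapped by O2 and the hydroperoxide is reduced by the phosphite, while the unactivated 1,2-disubstituted C9=C11 olefin is a poor hydrogen-atom acceptor. Oxygen should enter C2 on the face opposite the axial C10 and C4 methyls, which is also the equatorial, thermodynamically preferred position.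

Step 13
Reactants: 20 methyl 3-[(1S,2S,4S)-2-[(1Z,4S)-6-(tert-butyldimethylsilyloxy)-4-methylhex-1-en-1-yl]-4-hydroxy-2,6,6-trimethyl-5-oxocyclohexyl]propanoate
Product: 21 methyl 3-[(1S,2S,4S,5R)-2-[(1Z,4S)-6-(tert-butyldimethylsilyloxy)-4-methylhex-1-en-1-yl]-4,5-dihydroxy-2,6,6-trimethylcyclohexyl]propanoate
Conditions: LiBH(s-Bu)3 (2.5 equiv), THF, −78 °C; aqueous work-up
Reagents that add atoms: none
Why: Bulky trialkylborohydride reduction; axial approach to C3 is blocked by the axial hydrogens at C1 and C5, so hydride should arrive along the equatorial path and leave the axial alcohol cis to the C2 hydroxyl, as known for 4,4-dimethyl-3-ketones. The ester is not reduced at −78 °C.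

Step 14
Reactants: 21 methyl 3-[(1S,2S,4S,5R)-2-[(1Z,4S)-6-(tert-butyldimethylsilyloxy)-4-methylhex-1-en-1-yl]-4,5-dihydroxy-2,6,6-trimethylcyclohexyl]propanoate
Product: 22 2,3-O-isopropylidene acetal (acetonide) of diol 21, methyl ester, all stereocentres as in 21
Conditions: 2,2-dimethoxypropane, PPTS (cat.), CH2Cl2, rt
Reagents that add atoms: 2,2-dimethoxypropane, COC(C)(C)OC
Why: Acetonide formation by transketalisation, favourable for a cis-1,2-diol; it masks both hydroxyls for the base, radical and organometallic steps, and the mild acid leaves the silyl ether intact.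

Step 15
Reactants: 22 acetonide methyl ester
Product: 23 carboxylic acid corresponding to 22 (C8 acid, otherwise unchanged)
Conditions: LiOH, THF/MeOH/H2O, rt; then dilute HCl to pH 4, 0 °C
Reagents that add atoms: lithium hydroxide, [Li+].[OH-]
Why: Saponification of the methyl ester; acetonide and silyl ether are stable to aqueous hydroxide, and the acidification is stopped at pH 4.

Step 16
Reactants: 23 acetonide carboxylic acid
Product: 24 Se-phenyl selenoester of 23 (C8 acyl selenide, otherwise unchanged)
Conditions: (PhSe)2, PBu3, CH2Cl2, rt
Reagents that add atoms: diphenyl diselenide, c1ccc(cc1)[Se][Se]c1ccccc1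
Why: Redox condensation of a carboxylic acid with a diselenide and a phosphine (acyloxyphosphonium, then selenolate attack) gives the standard acyl radical precursor.

Step 17
Reactants: 24 Se-phenyl selenoester
Product: 25 (2S,3R,5S,9S,10R,13S)-15-(tert-butyldimethylsilyloxy)-2,3-(isopropylidenedioxy)-17-norlabdan-8-one (labdane numbering; trans-fused decalin-8-one with the chain equatorial at C9)
Conditions: Bu3SnH (syringe pump), AIBN (cat.), benzene (0.005 M), 80 °C
Reagents that add atoms: none
Why: Acyl radical cyclisation; the stannyl radical abstracts the phenylseleno group, the C8 acyl radical adds 6-exo-trig to C9 of the C9=C11 olefin through a chair transition state that gives the trans-decalin, and the C11 radical is reduced by the stannane; high dilution and slow addition suppress direct reduction and decarbonylation. The chain at C9 should take the equatorial position, which is also the thermodynamic one because C9 is α to the new ketone, so any axial epimer is corrected by brief exposure to DBU.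

Step 18
Reactants: 25 17-norlabdan-8-one acetonide silyl ether
Product: 27 (2S,3R,5S,9S,10R,13S)-15-(tert-butyldimethylsilyloxy)-2,3-(isopropylidenedioxy)-17-norlabd-7-en-8-yl trifluoromethanesulfonate, via potassium C7 enolate 26 (not isolated)
Conditions: KN(SiMe3)2, THF, −78 °C; then PhNTf2, −78 to 0 °C
Reagents that add atoms: N-phenylbis(trifluoromethanesulfonimide), FC(F)(F)S(=O)(=O)N(c1ccccc1)S(=O)(=O)C(F)(F)F
Why: Kinetic enolisation with a bulky amide base should remove a C7 hydrogen rather than the hindered tertiary C9 hydrogen, and O-triflation of the enolate fixes the double bond at C7=C8.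

Step 19
Reactants: 27 C8 enol triflate
Product: 28 (2S,3R,5S,9R,10S,13S)-15-(tert-butyldimethylsilyloxy)-2,3-(isopropylidenedioxy)labd-7-ene
Conditions: MeMgBr, Fe(acac)3 (5 mol %), THF/NMP, −30 to 0 °C
Reagents that add atoms: methylmagnesium bromide, C[Mg]Br
Why: Iron-catalysed Kumada-type cross-coupling of an enol triflate with a methyl Grignard reagent replaces the triflate by the C17 methyl without moving the olefin; acetal and silyl ether are inert.

Step 20
Reactants: 28 labd-7-ene acetonide silyl ether
Product: 29 (2S,3R,5S,9R,10S,13S)-labd-7-ene-2,3,15-triol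
Conditions: 1 M HCl (aq), THF, rt
Reagents that add atoms: none
Why: Acid hydrolysis removes the acetonide and the primary silyl ether in one operation; in dilute acid at room temperature the trisubstituted olefin should not migrate.

Step 21
Reactants: 29 labd-7-ene-2,3,15-triol
Product: 30 (2S,3R,5S,9R,10S,13S)-3-hydroxylabd-7-ene-2,15-diyl diacetate (CNP0144124.1)
Conditions: Ac2O (2.2 equiv), pyridine, CH2Cl2, 0 °C to rt
Reagents that add atoms: acetic anhydride, CC(=O)OC(C)=O
Why: Acetylation under steric control; the primary C15 and the equatorial C2 hydroxyls react, while the axial C3 hydroxyl beside the gem-dimethyl group should not without a nucleophilic catalyst. The monoacetate on the equatorial oxygen is also the favoured one should acyl migration occur.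

## Compound list

1 | methyl pent-4-enoate | C=CCCC(=O)OC | starting material
2 | methacrolein | CC(=C)C=O | starting material
3 | methyl (E)-5-methyl-6-oxohex-4-enoate | O=C/C(C)=C/CCC(=O)OC | intermediate
4 | (E)-4-methoxybut-3-en-2-one | CO/C=C/C(C)=O | starting material
5 | (E)-tert-butyl[(4-methoxybuta-1,3-dien-2-yl)oxy]dimethylsilane | CO/C=C/C(O[Si](C)(C)C(C)(C)C)=C | intermediate
6 | methyl 3-[(1R,2S)-5-(tert-butyldimethylsilyloxy)-2-formyl-3-methoxy-2-methylcyclohex-4-en-1-yl]propanoate (methoxy carbon as epimers) | O=C[C@]1(C)C(OC)C=C(O[Si](C)(C)C(C)(C)C)C[C@H]1CCC(=O)OC | intermediate (not isolated)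
7 | methyl 3-[(1R,2S)-2-formyl-2-methyl-5-oxocyclohex-3-en-1-yl]propanoate | O=C[C@]1(C)C=CC(=O)C[C@H]1CCC(=O)OC | intermediate
8 | dimethyl 3-methylpentanedioate | COC(=O)CC(C)CC(=O)OC | starting material
9 | (R)-5-methoxy-3-methyl-5-oxopentanoic acid | COC(=O)C[C@H](C)CC(=O)O | intermediate
10 | methyl (R)-5-hydroxy-3-methylpentanoate | COC(=O)C[C@H](C)CCO | intermediate
11 | methyl (R)-5-(tert-butyldimethylsilyloxy)-3-methylpentanoate | COC(=O)C[C@H](C)CCO[Si](C)(C)C(C)(C)C | intermediate
12 | (S)-5-(tert-butyldimethylsilyloxy)-3-methylpentan-1-ol | OCC[C@H](C)CCO[Si](C)(C)C(C)(C)C | intermediate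
13 | (R)-tert-butyl[(5-iodo-3-methylpentyl)oxy]dimethylsilane | ICC[C@H](C)CCO[Si](C)(C)C(C)(C)C | intermediate
14 | [(R)-5-(tert-butyldimethylsilyloxy)-3-methylpentyl]triphenylphosphonium iodide | [I-].CC(C)(C)[Si](C)(C)OCC[C@@H](C)CC[P+](c1ccccc1)(c1ccccc1)c1ccccc1 | intermediate
15 | [(R)-5-(tert-butyldimethylsilyloxy)-3-methylpentylidene]triphenylphosphorane | CC(C)(C)[Si](C)(C)OCC[C@@H](C)CC=P(c1ccccc1)(c1ccccc1)c1ccccc1 | intermediate (not isolated)
16 | methyl 3-[(1R,2R)-2-[(1Z,4S)-6-(tert-butyldimethylsilyloxy)-4-methylhex-1-en-1-yl]-2-methyl-5-oxocyclohex-3-en-1-yl]propanoate | CC(C)(C)[Si](C)(C)OCC[C@@H](C)C/C=C\[C@]1(C)C=CC(=O)C[C@H]1CCC(=O)OC | intermediate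
17 | C4-monomethyl analogue of 16 (C4 epimers) | CC(C)(C)[Si](C)(C)OCC[C@@H](C)C/C=C\[C@]1(C)C=CC(=O)C(C)[C@H]1CCC(=O)OC | intermediate (not isolated)
18 | methyl 3-[(1S,2R)-2-[(1Z,4S)-6-(tert-butyldimethylsilyloxy)-4-methylhex-1-en-1-yl]-2,6,6-trimethyl-5-oxocyclohex-3-en-1-yl]propanoate | CC(C)(C)[Si](C)(C)OCC[C@@H](C)C/C=C\[C@]1(C)C=CC(=O)C(C)(C)[C@H]1CCC(=O)OC | intermediate
19 | C2 hydroperoxide of the saturated ketone (OOH cis to H5) | CC(C)(C)[Si](C)(C)OCC[C@@H](C)C/C=C\[C@]1(C)C[C@H](OO)C(=O)C(C)(C)[C@H]1CCC(=O)OC | intermediate (not isolated)
20 | methyl 3-[(1S,2S,4S)-2-[(1Z,4S)-6-(tert-butyldimethylsilyloxy)-4-methylhex-1-en-1-yl]-4-hydroxy-2,6,6-trimethyl-5-oxocyclohexyl]propanoate | CC(C)(C)[Si](C)(C)OCC[C@@H](C)C/C=C\[C@]1(C)C[C@H](O)C(=O)C(C)(C)[C@H]1CCC(=O)OC | intermediate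
21 | methyl 3-[(1S,2S,4S,5R)-2-[(1Z,4S)-6-(tert-butyldimethylsilyloxy)-4-methylhex-1-en-1-yl]-4,5-dihydroxy-2,6,6-trimethylcyclohexyl]propanoate | CC(C)(C)[Si](C)(C)OCC[C@@H](C)C/C=C\[C@]1(C)C[C@H](O)[C@H](O)C(C)(C)[C@H]1CCC(=O)OC | intermediate
22 | acetonide of 21 (methyl ester) | CC(C)(C)[Si](C)(C)OCC[C@@H](C)C/C=C\[C@]1(C)C[C@@H]2OC(C)(C)O[C@@H]2C(C)(C)[C@H]1CCC(=O)OC | intermediate
23 | acetonide carboxylic acid | CC(C)(C)[Si](C)(C)OCC[C@@H](C)C/C=C\[C@]1(C)C[C@@H]2OC(C)(C)O[C@@H]2C(C)(C)[C@H]1CCC(=O)O | intermediate
24 | acetonide Se-phenyl selenoester | CC(C)(C)[Si](C)(C)OCC[C@@H](C)C/C=C\[C@]1(C)C[C@@H]2OC(C)(C)O[C@@H]2C(C)(C)[C@H]1CCC(=O)[Se]c1ccccc1 | intermediate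
25 | (2S,3R,5S,9S,10R,13S)-15-(tert-butyldimethylsilyloxy)-2,3-(isopropylidenedioxy)-17-norlabdan-8-one | CC(C)(C)[Si](C)(C)OCC[C@@H](C)CC[C@@H]1C(=O)CC[C@@H]2C(C)(C)[C@H]3OC(C)(C)O[C@H]3C[C@@]12C | intermediate
26 | potassium C7 enolate of 25 | [K+].CC(C)(C)[Si](C)(C)OCC[C@@H](C)CC[C@@H]1C([O-])=CC[C@@H]2C(C)(C)[C@H]3OC(C)(C)O[C@H]3C[C@@]12C | intermediate (not isolated)
27 | (2S,3R,5S,9S,10R,13S)-15-(tert-butyldimethylsilyloxy)-2,3-(isopropylidenedioxy)-17-norlabd-7-en-8-yl trifluoromethanesulfonate | CC(C)(C)[Si](C)(C)OCC[C@@H](C)CC[C@@H]1C(OS(=O)(=O)C(F)(F)F)=CC[C@@H]2C(C)(C)[C@H]3OC(C)(C)O[C@H]3C[C@@]12C | intermediate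
28 | (2S,3R,5S,9R,10S,13S)-15-(tert-butyldimethylsilyloxy)-2,3-(isopropylidenedioxy)labd-7-ene | CC(C)(C)[Si](C)(C)OCC[C@@H](C)CC[C@@H]1C(C)=CC[C@@H]2C(C)(C)[C@H]3OC(C)(C)O[C@H]3C[C@@]12C | intermediate
29 | (2S,3R,5S,9R,10S,13S)-labd-7-ene-2,3,15-triol | OCC[C@@H](C)CC[C@@H]1C(C)=CC[C@@H]2C(C)(C)[C@@H](O)[C@@H](O)C[C@@]12C | intermediate
30 | (2S,3R,5S,9R,10S,13S)-3-hydroxylabd-7-ene-2,15-diyl diacetate | CC(=O)OCC[C@@H](C)CC[C@@H]1C(C)=CC[C@@H]2C(C)(C)[C@@H](O)[C@@H](OC(C)=O)C[C@@]12C | target

## Step count and risks

Total: 21 steps. Longest linear sequence: 18 steps (steps 4–9, then 10–21, from 8 to 30). The branch through the key step runs 14 steps (steps 1, 3, 10–21).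

**Step 3 (key step).** Most likely failures: the diene attacks the boron-bound carbonyl (hetero-Diels–Alder or aldol-type pathway) instead of the C=C bond; the acidic catalyst decomposes the diene before the sluggish trisubstituted enal reacts; or facial selectivity is low or opposite to the model. In the last case the (R)-catalyst is used.
Fallback: start again from 3 and use the more nucleophilic (E)-3-(tert-butyldimethylsilyloxy)-N,N-dimethylbuta-1,3-dien-1-amine F1. Such dienes add to the C=C bond of α-substituted enals at low temperature under a neutral salen complex of trivalent chromium, (salen)Cr(SbF6), where salen is the dianion of N,N'-bis(3,5-di-tert-butylsalicylidene)cyclohexane-1,2-diamine. The ligand antipode is chosen for Re-face attack. The amino enol silyl ether cycloadduct F2 is then treated with acid, which hydrolyses the enol ether and eliminates dimethylamine, rejoining the route at 7.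

**Step 10.** Most likely failure: proton transfer from C4 of the enone to the basic ylide, or addition of the ylide to the enone, competing with olefination of the hindered neopentyl aldehyde.
Fallback: start from 6, isolated by omitting the acid treatment of step 3, in which the ketone is masked as its enol silyl ether. Its Wittig reaction with ylide 15 gives the chain-extended methoxy enol silyl ether F3. Dilute HCl in THF at 0 °C, which cleaves the enol silyl ether much faster than the primary silyl ether, then releases the enone and returns to 16.

**Step 11.** Most likely failure: enolisation of the ester arm, followed by intramolecular Michael addition of C7 to C1 or acylation of the C4 enolate by the ester.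
Fallback: start from 16 and saponify (LiOH) to the enone carboxylic acid F4, whose carboxylate is neither a Michael donor nor an acylating agent. Dimethylate it as the lithium carboxylate (LiN(i-Pr)2, MeI, −78 °C, two cycles) to the 4,4-dimethyl enone acid F5, then re-esterify with Me3SiCHN2 to return to 18.

**Step 12.** Most likely failure: hydrogen-atom transfer to the C9=C11 olefin, conjugate reduction without oxygen capture, or poor facial selectivity at C2.
Fallback: start from 18 and work in two polar steps. Conjugate reduction with [(Ph3P)CuH]6 gives the saturated 4,4-dimethyl ketone F6. Its only possible enolate (C2), formed with KN(SiMe3)2, is hydroxylated with 2-(phenylsulfonyl)-3-phenyloxaziridine from the face away from the axial methyls, returning to 20.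

**Step 17.** Most likely failure: addition to C9, next to the quaternary C10, is slow, so the acyl radical is reduced to the aldehyde, decarbonylates, or closes 7-endo at C11.
Fallback: a polar ring closure from 22. i-Bu2AlH at −78 °C gives the C8 aldehyde F7. A Me2AlCl-promoted intramolecular carbonyl-ene reaction then forms C8–C9 with shift of the olefin to C11=C12, giving the bicyclic homoallylic alcohol F8. Hydrogenation (H2, Pd/C) gives the saturated C8 alcohol F9, and Swern oxidation followed by DBU equilibration at C9 returns to 25.

**Step 21.** Most likely failure: incomplete discrimination between the C2 and C3 hydroxyls, giving triacetate or mixtures.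
Fallback: start from 29 and form with Bu2SnO the 2,3-O-dibutylstannylene acetal F10 of the cis-diol. AcCl and Et3N then acylate the primary hydroxyl and the tin-bound equatorial oxygen at C2, the known regiochemistry for stannylene acetals of cis-diols, giving 30.

## Further compounds

F1 | step 3 | (E)-3-(tert-butyldimethylsilyloxy)-N,N-dimethylbuta-1,3-dien-1-amine | CN(C)/C=C/C(O[Si](C)(C)C(C)(C)C)=C
F2 | step 3 | amino enol silyl ether cycloadduct (amino carbon as epimers) | O=C[C@]1(C)C(N(C)C)C=C(O[Si](C)(C)C(C)(C)C)C[C@H]1CCC(=O)OC
F3 | step 10 | chain-extended methoxy enol silyl ether (methoxy carbon as epimers) | CC(C)(C)[Si](C)(C)OCC[C@@H](C)C/C=C\[C@]1(C)C(OC)C=C(O[Si](C)(C)C(C)(C)C)C[C@H]1CCC(=O)OC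
F4 | step 11 | enone carboxylic acid from 16 | CC(C)(C)[Si](C)(C)OCC[C@@H](C)C/C=C\[C@]1(C)C=CC(=O)C[C@H]1CCC(=O)O
F5 | step 11 | 4,4-dimethyl enone carboxylic acid | CC(C)(C)[Si](C)(C)OCC[C@@H](C)C/C=C\[C@]1(C)C=CC(=O)C(C)(C)[C@H]1CCC(=O)O
F6 | step 12 | saturated 4,4-dimethyl ketone ester | CC(C)(C)[Si](C)(C)OCC[C@@H](C)C/C=C\[C@]1(C)CCC(=O)C(C)(C)[C@H]1CCC(=O)OC
F7 | step 17 | C8 aldehyde of the acetonide | CC(C)(C)[Si](C)(C)OCC[C@@H](C)C/C=C\[C@]1(C)C[C@@H]2OC(C)(C)O[C@@H]2C(C)(C)[C@H]1CCC=O
F8 | step 17 | bicyclic C8 alcohol with (E)-C11=C12 olefin (C8 epimers) | CC(C)(C)[Si](C)(C)OCC[C@@H](C)/C=C/[C@@H]1C(O)CC[C@@H]2C(C)(C)[C@H]3OC(C)(C)O[C@H]3C[C@@]12C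
F9 | step 17 | saturated bicyclic C8 alcohol (C8 epimers) | CC(C)(C)[Si](C)(C)OCC[C@@H](C)CC[C@@H]1C(O)CC[C@@H]2C(C)(C)[C@H]3OC(C)(C)O[C@H]3C[C@@]12C
F10 | step 21 | 2,3-O-dibutylstannylene acetal of triol 29 | OCC[C@@H](C)CC[C@@H]1C(C)=CC[C@@H]2C(C)(C)[C@H]3O[Sn](CCCC)(CCCC)O[C@H]3C[C@@]12C
A1 | alternative 1 | trans-fused 8-oxo decalin with complete chain, 2,3-acetonide and 15-silyl ether (identical with 25) | CC(C)(C)[Si](C)(C)OCC[C@@H](C)CC[C@@H]1C(=O)CC[C@@H]2C(C)(C)[C@H]3OC(C)(C)O[C@H]3C[C@@]12C
A2 | alternative 1 | ring A Se-phenyl selenoester with C9=C11 olefin (identical with 24) | CC(C)(C)[Si](C)(C)OCC[C@@H](C)C/C=C\[C@]1(C)C[C@@H]2OC(C)(C)O[C@@H]2C(C)(C)[C@H]1CCC(=O)[Se]c1ccccc1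
A3 | alternative 2 | 2-deacetyl target (2,3-cis-diol, 15-acetate) | CC(=O)OCC[C@@H](C)CC[C@@H]1C(C)=CC[C@@H]2C(C)(C)[C@@H](O)[C@@H](O)C[C@@]12C
A4 | alternative 2 | ring B dialdehyde with formyl groups at C2 and C3 | CC(=O)OCC[C@@H](C)CC[C@@H]1C(C)=CC[C@H](C(C)(C)C=O)[C@@]1(C)CC=O
A5 | alternative 3 | trans-fused bicyclic 8-oxo 11-methyl ester, 2,3-acetonide | COC(=O)[C@@H]1C(=O)CC[C@@H]2C(C)(C)[C@H]3OC(C)(C)O[C@H]3C[C@@]12C
A6 | alternative 3 | monocyclic β-keto ester with C5=C10 olefin, 2,3-acetonide | COC(=O)CC(=O)CCC1=C(C)C[C@@H]2OC(C)(C)O[C@@H]2C1(C)C
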